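**Retrosynthetic overview**
- Target ⇐ its dimethyl ester ⇐ key step: ring A and the γ-lactone are closed together by oxidative radical lactone annulation of a malonate onto the C5=C10 alkene of a ring B/C/D tricycle. The C4–C5 bond joins two normally nucleophilic carbons through an oxidised malonate (malonyl radical, an enolonium equivalent) and sets C4, C5 and C10.
- The cyclopentene with its malonate side chain ⇐ C10 enol triflate + B-alkyl Suzuki coupling with hydroborated dimethyl allylmalonate.
- Ring D ⇐ intramolecular Nozaki–Hiyama–Kishi addition of a 2-bromoallyl group to the C13 ketone; quaternary C8 ⇐ Hosomi–Sakurai angular allylation of a hydrindenedione whose angular C9 ester blocks enolisation and is later removed.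
- Hydrindenedione ⇐ dimethyl 3-oxopentanedioate + methyl bromoacetate (Dieckmann, ring B) + but-3-en-2-one (Michael, then ring C closure through an enol triflate), resolved once.
- Ring order: B → C → D → A with lactone.

Assumption 1: locants are gibberellane locants (C7 = carboxyl carbon on C6; C18, C19 = the two carboxyl carbons on C4). "β" is the face of ring B that carries H-5, H-9, C-7 and C-15 in the target; "α" is the face that carries C-4, O-10, C-11 and C-14. "The target gibberellin" is the compound of the task, 13-hydroxy-20-norgibberell-16-ene-7,18,19-trioic acid 19,10-lactone.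
Assumption 2: the absolute configuration is introduced by chromatographic resolution of racemic 7; half of the material is discarded there. The route is a paper proposal and has not been run.

Step 1
Reactants: 1 dimethyl 3-oxopentanedioate; 2 methyl bromoacetate
Product: 4 dimethyl 2,4-dioxocyclopentane-1,3-dicarboxylate, via triester 3 (not isolated)
Conditions: NaOMe (1.0 equiv), MeOH, 0 °C, then 2, rt; then NaOMe (1.2 equiv), reflux; aq HCl
Reagents that add atoms: none
Why: C-alkylation of the β-keto diester enolate, then Dieckmann condensation of the unsubstituted β-keto ester α-carbon (C9) onto the new acetate ester (C10); the closure is reversible and is funnelled to the five-membered ring whose tricarbonyl enolate is the most stabilised, and no fixed stereocentre is formed yet.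

Step 2
Reactants: 4 dimethyl 2,4-dioxocyclopentane-1,3-dicarboxylate; 5 but-3-en-2-one
Product: 6 dimethyl 2,4-dioxo-3-(3-oxobutyl)cyclopentane-1,3-dicarboxylate (racemic)
Conditions: Et3N (10 mol %), 5 (1.0 equiv), MeCN, rt
Reagents that add atoms: none
Why: Michael addition of the most acidic carbon (C9, between two ketones and an ester), as in the first stage of a Hajos–Parrish sequence; C9 becomes a quaternary stereocentre, formed as the racemate.

Step 3
Reactants: 6 dimethyl 2,4-dioxo-3-(3-oxobutyl)cyclopentane-1,3-dicarboxylate
Product: 7 racemic dimethyl 4-oxo-3-(3-oxobutyl)-2-{[(trifluoromethyl)sulfonyl]oxy}cyclopent-1-ene-1,3-dicarboxylate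
Conditions: NaH (1.05 equiv), THF, 0 °C; PhNTf2, 0 °C to rt; cold dilute aq HCl work-up
Reagents that add atoms: N-phenylbis(trifluoromethanesulfonimide), O=S(=O)(N(c1ccccc1)S(=O)(=O)C(F)(F)F)C(F)(F)F
Why: enol triflate formation at the only remaining 1,3-dicarbonyl unit (C6-H between the C8 ketone and the C7 ester), which marks C8 and not C10 as the electrophile for ring C and removes the labile C6 stereocentre.

Step 4
Reactants: 7 racemic enol triflate
Product: 8 dimethyl (3S)-4-oxo-3-(3-oxobutyl)-2-{[(trifluoromethyl)sulfonyl]oxy}cyclopent-1-ene-1,3-dicarboxylate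
Conditions: preparative SFC, amylose tris(3,5-dimethylphenylcarbamate) phase, CO2/MeOH
Reagents that add atoms: none
Why: chromatographic resolution on a chiral stationary phase; 7 has a single, configurationally stable quaternary stereocentre (C9), and the (3S) isomer has the C9 configuration that later directs C8.

Step 5
Reactants: 8 (3S)-enol triflate
Product: 9 dimethyl (7aS)-1,5-dioxo-2,3,5,6,7,7a-hexahydro-1H-indene-3,7a-dicarboxylate
Conditions: Pd(PPh3)4 (10 mol %), K3PO4, dioxane, 80 °C
Reagents that add atoms: none
Why: intramolecular palladium-catalysed α-alkenylation of the methyl ketone enolate with the vinyl triflate closes six-membered ring C at C8 (the alternative enolate carbon would give a four-membered ring); the first-formed C6=C8 isomer equilibrates with the conjugated enone through the dienolate, and C9 is untouched.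

Step 6
Reactants: 9 hydrindenedione diester; 10 (2-bromoprop-2-en-1-yl)trimethylsilane
Product: 11 dimethyl 3a-(2-bromoprop-2-en-1-yl)-1,5-dioxooctahydro-1H-indene-3,7a-dicarboxylate (cis-fused, bromoallyl β on C8)
Conditions: TiCl4, CH2Cl2, −78 to −30 °C; H2O
Reagents that add atoms: none
Why: Hosomi–Sakurai conjugate allylation at the ring-fusion β-carbon, the classical way to place an angular allyl group on a fused enone; addition occurs on the face that gives the cis-fused hydrindane, i.e. cis to the angular C9 ester, which sets quaternary C8 with C15 β.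

Step 7
Reactants: 11 bromoallyl diketone
Product: 12 dimethyl 6-hydroxy-5-methylidene-1-oxooctahydro-3a,6-methanoazulene-3,8a(1H)-dicarboxylate
Conditions: CrCl2 (6 equiv), NiCl2 (5 mol %), DMSO, rt to 50 °C; H2O
Reagents that add atoms: none
Why: intramolecular Nozaki–Hiyama–Kishi addition of the vinylchromium species to the C13 cyclohexanone closes ring D as the bicyclo[3.2.1]octane with bridgehead hydroxyl and exocyclic methylene; the neopentyl C10 ketone would give a strained bicyclo[2.2.1] ring, and the β tether fixes the C13 configuration.

Step 8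
Reactants: 12 tricyclic keto diester
Product: 13 methyl 6-hydroxy-5-methylidene-1-oxooctahydro-1H-3a,6-methanoazulene-3-carboxylate (H-9 β, C6 ester β)
Conditions: LiCl, DMSO, H2O, 140 °C; then NaOMe (0.3 equiv), MeOH, 50 °C
Reagents that add atoms: none
Why: Krapcho dealkoxycarbonylation removes only the β-keto angular ester; base equilibration is then expected to place H-9 for the cis B/C fusion and the C6 ester on the convex β face, where it avoids the C14 methylene.

Step 9
Reactants: 13 tricyclic keto ester
Product: 14 C10 enol triflate of 13 (C5=C10)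
Conditions: KN(SiMe3)2 (2.2 equiv), THF, −78 °C; PhNTf2 (1.1 equiv), −78 to 0 °C; cold dilute aq HCl work-up
Reagents that add atoms: N-phenylbis(trifluoromethanesulfonimide), O=S(=O)(N(c1ccccc1)S(=O)(=O)C(F)(F)F)C(F)(F)F
Why: kinetic deprotonation at the C5 methylene rather than the hindered ring-fusion methine C9, then O-triflation of the enolate (the first equivalent of base parks the tertiary alcohol as its hindered alkoxide); no stereocentre is touched at −78 °C.

Step 10
Reactants: 14 enol triflate; 15 dimethyl 2-(prop-2-en-1-yl)propanedioate
Product: 17 cyclopentene malonate (chain C1–C4 on C10), via alkylborane 16 (not isolated)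
Conditions: 15, 9-BBN, THF, rt; then 14, PdCl2(dppf) (5 mol %), aq K3PO4, DMF, rt
Reagents that add atoms: none
Why: anti-Markovnikov hydroboration, then B-alkyl Suzuki–Miyaura coupling with the enol triflate, attaches C1–C4 to C10 without moving the C5=C10 alkene; phosphate at rt should leave the allylic C6 ester centre alone.

Step 11
Reactants: 17 cyclopentene malonate
Product: 18 dimethyl ester of the target gibberellin
Conditions: Mn(OAc)3·2H2O (2.2 equiv), AcOH, 50 °C, degassed
Reagents that add atoms: none
Why: oxidative radical lactone annulation: trivalent manganese oxidises the malonate enol to an electrophilic malonyl radical, so C4 bonds to alkene carbon C5 in a 6-endo cyclisation (ring A), and the tertiary C10 radical is oxidised to the cation and captured by the cis ester carbonyl with loss of methyl acetate; attack anti to the β C6 ester puts C4 on the α face and the lactone oxygen must follow on the same face, which sets C5, C10 and C4 together.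

Step 12
Reactants: 18 dimethyl ester of the target gibberellin
Product: 19 the target gibberellin
Conditions: LiSPr, HMPA, rt; dilute HCl
Reagents that add atoms: none
Why: SN2 demethylation of both hindered methyl esters by thiolate; the lactone has a tertiary alkyl oxygen and cannot be cleaved this way, and no stereocentre is enolisable under these conditions.

**Compound list**
1 | dimethyl 3-oxopentanedioate | COC(=O)CC(=O)CC(=O)OC | starting material
2 | methyl bromoacetate | COC(=O)CBr | starting material
3 | dimethyl 2-(2-methoxy-2-oxoethyl)-3-oxopentanedioate | COC(=O)CC(=O)C(CC(=O)OC)C(=O)OC | intermediate (not isolated)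
4 | dimethyl 2,4-dioxocyclopentane-1,3-dicarboxylate (keto form drawn; ring carbons = C6, C8, C9, C10, C5) | COC(=O)C1CC(=O)C(C(=O)OC)C1=O | intermediate
5 | but-3-en-2-one | CC(=O)C=C | starting material
6 | dimethyl 2,4-dioxo-3-(3-oxobutyl)cyclopentane-1,3-dicarboxylate, racemic at C3 (= C9), C1 epimerisable | COC(=O)C1CC(=O)C(CCC(C)=O)(C(=O)OC)C1=O | intermediate
7 | racemic dimethyl 4-oxo-3-(3-oxobutyl)-2-{[(trifluoromethyl)sulfonyl]oxy}cyclopent-1-ene-1,3-dicarboxylate | COC(=O)C1=C(OS(=O)(=O)C(F)(F)F)C(CCC(C)=O)(C(=O)OC)C(=O)C1 | intermediate
8 | dimethyl (3S)-4-oxo-3-(3-oxobutyl)-2-{[(trifluoromethyl)sulfonyl]oxy}cyclopent-1-ene-1,3-dicarboxylate | COC(=O)C1=C(OS(=O)(=O)C(F)(F)F)[C@](CCC(C)=O)(C(=O)OC)C(=O)C1 | intermediate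
9 | dimethyl (7aS)-1,5-dioxo-2,3,5,6,7,7a-hexahydro-1H-indene-3,7a-dicarboxylate (angular ester on C9; C3 = C6 is an epimer mixture) | COC(=O)C1CC(=O)[C@]2(C(=O)OC)CCC(=O)C=C12 | intermediate
10 | (2-bromoprop-2-en-1-yl)trimethylsilane | C=C(Br)C[Si](C)(C)C | starting material
11 | dimethyl 3a-(2-bromoprop-2-en-1-yl)-1,5-dioxooctahydro-1H-indene-3,7a-dicarboxylate; cis-fused, bromoallyl on C8 and ester on C9 both β, C6 epimer mixture | C=C(Br)C[C@]12CC(=O)CC[C@@]1(C(=O)OC)C(=O)CC2C(=O)OC | intermediate
12 | dimethyl 6-hydroxy-5-methylidene-1-oxooctahydro-3a,6-methanoazulene-3,8a(1H)-dicarboxylate; rings B/C/D, C13 bridgehead OH, C15–C16 bridge β, C9 ester β, C6 epimer mixture | C=C1C[C@]23C[C@@]1(O)CC[C@@]2(C(=O)OC)C(=O)CC3C(=O)OC | intermediate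
13 | methyl 6-hydroxy-5-methylidene-1-oxooctahydro-1H-3a,6-methanoazulene-3-carboxylate; C10 ketone, H-9 β, C6 ester β | C=C1C[C@]23C[C@@]1(O)CC[C@H]2C(=O)C[C@@H]3C(=O)OC | intermediate
14 | methyl 6-hydroxy-5-methylidene-1-{[(trifluoromethyl)sulfonyl]oxy}-3,4,5,6,7,8-hexahydro-3a,6-methanoazulene-3(8aH)-carboxylate; C5=C10 enol triflate | C=C1C[C@]23C[C@@]1(O)CC[C@H]2C(OS(=O)(=O)C(F)(F)F)=C[C@@H]3C(=O)OC | intermediate
15 | dimethyl 2-(prop-2-en-1-yl)propanedioate | C=CCC(C(=O)OC)C(=O)OC | starting material
16 | dimethyl 2-[3-(9-borabicyclo[3.3.1]nonan-9-yl)propyl]propanedioate | COC(=O)C(CCCB1C2CCCC1CCC2)C(=O)OC | intermediate (not isolated)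
17 | dimethyl 2-{3-[6-hydroxy-3-(methoxycarbonyl)-5-methylidene-3,4,5,6,7,8-hexahydro-3a,6-methanoazulen-1(8aH)-yl]propyl}propanedioate; C5=C10 alkene, chain on C10 | C=C1C[C@]23C[C@@]1(O)CC[C@H]2C(CCCC(C(=O)OC)C(=O)OC)=C[C@@H]3C(=O)OC | intermediate
18 | dimethyl ester of the target gibberellin (C7 and C18 methyl esters, 19,10-lactone, 13-hydroxy, 16-ene) | C=C1C[C@]23C[C@@]1(O)CC[C@H]2[C@@]12CCC[C@@](C(=O)OC)(C(=O)O1)[C@H]2[C@@H]3C(=O)OC | intermediate
19 | the target gibberellin, 13-hydroxy-20-norgibberell-16-ene-7,18,19-trioic acid 19,10-lactone (free C7 and C18 acids) | C=C1C[C@]23C[C@@]1(O)CC[C@H]2[C@@]12CCC[C@@](C(=O)O)(C(=O)O1)[C@H]2[C@@H]3C(=O)O | target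

**Step count:** 12 steps in total; the longest linear sequence is 12 steps (1 → 19).

**The three steps most likely to fail, each with a fallback**

Step 5 (ring C closure). The coupling has to form a bond to a tetrasubstituted vinyl carbon next to the quaternary C9, and warm phosphate could instead trigger retro-Claisen opening or Claisen attack of the ketone enolate on the C9 ester. The fallback sets out from 8 and drops palladium for an ionic addition–elimination. NaOMe in MeOH at −20 °C exchanges the triflate for methoxide to give the methyl enol ether dimethyl (3S)-2-methoxy-4-oxo-3-(3-oxobutyl)cyclopent-1-ene-1,3-dicarboxylate F1. LiN(SiMe3)2 in THF at −78 °C then forms the methyl ketone enolate, which adds to the β-methoxy enoate and expels methoxide (vinylogous Claisen condensation). The route is rejoined at 9.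

Step 6 (angular allylation). The bromo-substituted allylsilane is a weak nucleophile, the β-carbon is fully substituted and flanked by a quaternary carbon, and the chelated C10 keto ester could be attacked instead. The fallback sets out from 9 and delivers the same group by 1,2-addition followed by anionic oxy-Cope rearrangement. 2,3-Dibromopropene and zinc dust in THF/aq NH4Cl (Barbier) add to the less hindered enone carbonyl C13 to give the tertiary alcohol dimethyl (7aS)-5-(2-bromoprop-2-en-1-yl)-5-hydroxy-1-oxo-2,3,5,6,7,7a-hexahydro-1H-indene-3,7a-dicarboxylate F2. KH and 18-crown-6 in THF then trigger the [3,3] shift; the 2-bromoallyl unit is symmetrical end to end, so it arrives at C8 unchanged and the C13 ketone is regenerated. The route is rejoined at 11. The face of delivery follows the face of the 1,2-addition, so the C8 configuration would have to be checked.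

Step 11 (key step). Three things could go wrong: the C10 radical or cation could eliminate instead of lactonising, the malonyl radical could attack the β face, or the oxidant could touch the tertiary allylic alcohol. The fallback sets out from 17 and makes the same C4–C5 bond by iodine-atom transfer instead of metal oxidation. NaH then I2 in THF give the iodomalonate dimethyl 2-iodo-2-{3-[6-hydroxy-3-(methoxycarbonyl)-5-methylidene-3,4,5,6,7,8-hexahydro-3a,6-methanoazulen-1(8aH)-yl]propyl}propanedioate F3. Et3B and air in benzene at rt start a 6-endo atom-transfer cyclisation that stops at the tertiary C10 iodide, the tetracyclic triester F4. AgOTf with 2,6-di-tert-butylpyridine in CH2Cl2 ionises the iodide and the cis ester closes the lactone with loss of methyl triflate. The route is rejoined at 18.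

Further compounds
F1 | step 5 | dimethyl (3S)-2-methoxy-4-oxo-3-(3-oxobutyl)cyclopent-1-ene-1,3-dicarboxylate | COC(=O)C1=C(OC)[C@](CCC(C)=O)(C(=O)OC)C(=O)C1
F2 | step 6 | dimethyl (7aS)-5-(2-bromoprop-2-en-1-yl)-5-hydroxy-1-oxo-2,3,5,6,7,7a-hexahydro-1H-indene-3,7a-dicarboxylate | COC(=O)C1CC(=O)[C@]2(C(=O)OC)CCC(O)(CC(Br)=C)C=C12
F3 | step 11 | dimethyl 2-iodo-2-{3-[6-hydroxy-3-(methoxycarbonyl)-5-methylidene-3,4,5,6,7,8-hexahydro-3a,6-methanoazulen-1(8aH)-yl]propyl}propanedioate | C=C1C[C@]23C[C@@]1(O)CC[C@H]2C(CCCC(I)(C(=O)OC)C(=O)OC)=C[C@@H]3C(=O)OC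
F4 | step 11 | C10 tertiary iodide of the ring A-closed triester (10-iodo, 4,4-bis(methoxycarbonyl), C4–C5 bond α, no lactone) | C=C1C[C@]23C[C@@]1(O)CC[C@H]2C2(I)CCCC(C(=O)OC)(C(=O)OC)[C@H]2[C@@H]3C(=O)OC
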